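**Retrosynthetic overview**

1. The cyclohexane is the last ring closed (only desilylation follows). It forms by a bromide-terminated cation–olefin cyclisation: the CH2 end of the vinyl group of an (R)-linalool unit attacks the ring-side terminus of a pentadienyl cation, and bromide is captured at the other vinyl carbon.
2. Enabling feature: the ring CH is allylic to the (E,E)-diene, so it can be one terminus of a cation delocalised over the five chain carbons from that ring CH to the oxane-bound CH. The adjoining ring atoms CH2–CHBr–C(CH3)(OH) map onto CH2=CH–C(CH3)(OH) of linalool.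
3. The cation precursor is a bis-allylic acetate. It comes from a Nozaki–Hiyama–Kishi union of an (E)-enal (from (R)-linalool by silylation, SeO2 and MnO2) with an (E)-iodovinyl bromo-oxane.
4. The bromo-oxane is made first, from geraniol: Sharpless epoxidation, CO2-mediated carbonate formation, 6-endo bromoetherification, carbonate cleavage with periodate, Takai olefination.
5. Ring order: oxane (step 3), then cyclohexane (step 11).

Key step: step 11

Remark: the SMILES is read as (1R,2S,4S) on the cyclohexane (dienyl group, Br and OH mutually cis; chair with dienyl, Br and CH3 equatorial, OH axial) and (2R,5S) on the oxane (Br trans to the dienyl group). The route is built for this diastereomer.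

**Route**

Step 1
Reactants: 1 geraniol
Product: 2 [(2R,3R)-3-methyl-3-(4-methylpent-3-en-1-yl)oxiran-2-yl]methanol
Conditions: Ti(OiPr)4 (cat.), D-(−)-diethyl tartrate (cat.), t-BuOOH, 4 Å MS, CH2Cl2, −20 °C
Reagents that add atoms: tert-butyl hydroperoxide CC(C)(C)OO
Why: Sharpless asymmetric epoxidation should oxidise only the allylic 2,3-alkene, and the D-tartrate complex should deliver oxygen to the face that gives the (2R,3R)-epoxide, which fixes the later quaternary oxane carbon.

Step 2
Reactants: 2 [(2R,3R)-3-methyl-3-(4-methylpent-3-en-1-yl)oxiran-2-yl]methanol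
Product: 3 (4S)-4-[(2R)-2-hydroxy-6-methylhept-5-en-2-yl]-1,3-dioxolan-2-one
Conditions: Cs2CO3 (cat.), CO2 (1 atm), 3 Å MS, DMF, 40 °C
Reagents that add atoms: carbon dioxide O=C=O
Why: Known carbonate formation from 2,3-epoxy alcohols: the alkoxide adds CO2 and the carbonate anion opens the epoxide at the secondary carbon (5-exo-tet SN2, inversion), so the tertiary oxygen keeps its configuration and the diol is masked as a bulky branched group.

Step 3
Reactants: 3 (4S)-4-[(2R)-2-hydroxy-6-methylhept-5-en-2-yl]-1,3-dioxolan-2-one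
Product: 4 (4S)-4-[(2R,5S)-5-bromo-2,6,6-trimethyloxan-2-yl]-1,3-dioxolan-2-one
Conditions: 2,4,4,6-tetrabromocyclohexa-2,5-dien-1-one, MeNO2, 0 °C → rt, dark
Reagents that add atoms: 2,4,4,6-tetrabromocyclohexa-2,5-dien-1-one O=C1C(Br)=CC(Br)(Br)C=C1Br
Why: Bromonium-induced 6-endo (Markovnikov) etherification of a γ,δ-unsaturated tertiary alcohol, known for 3-bromo-2,2,6-trimethyloxanes; in the chair transition state bromine and the branched dioxolanonyl group are equatorial and the methyl axial, which should set the CHBr carbon S (Br trans to the dioxolanonyl group).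

Step 4
Reactants: 4 (4S)-4-[(2R,5S)-5-bromo-2,6,6-trimethyloxan-2-yl]-1,3-dioxolan-2-one
Product: 6 (2R,5S)-5-bromo-2,6,6-trimethyloxane-2-carbaldehyde, via diol 5 (not isolated)
Conditions: K2CO3 (cat.), MeOH, rt; then AcOH to pH 7, NaIO4, H2O, 0 °C → rt
Reagents that add atoms: none
Why: Methanolysis of the cyclic carbonate and periodate glycol cleavage in one flask; the aldehyde has no α-hydrogen, so the quaternary centre cannot epimerise.

Step 5
Reactants: 6 (2R,5S)-5-bromo-2,6,6-trimethyloxane-2-carbaldehyde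
Product: 7 (2R,5S)-5-bromo-2-[(E)-2-iodoethenyl]-2,6,6-trimethyloxane
Conditions: CrCl2, CHI3, THF, 0 °C → rt
Reagents that add atoms: iodoform IC(I)I
Why: Takai iodo-olefination of a non-enolisable aldehyde, which should give the (E)-iodoalkene through anti elimination of the gem-dichromium adduct; the secondary alkyl bromide is not reduced by Cr(II) under these conditions.

Step 6
Reactants: 8 (R)-linalool [(3R)-3,7-dimethylocta-1,6-dien-3-ol]
Product: 9 {[(3R)-3,7-dimethylocta-1,6-dien-3-yl]oxy}triethylsilane
Conditions: Et3SiOTf, 2,6-lutidine, CH2Cl2, −78 → 0 °C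
Reagents that add atoms: triethylsilyl trifluoromethanesulfonate CC[Si](CC)(CC)OS(=O)(=O)C(F)(F)F
Why: Silylation of the tertiary allylic alcohol with a silyl triflate and a hindered base; the stereocentre is not touched.

Step 7
Reactants: 9 {[(3R)-3,7-dimethylocta-1,6-dien-3-yl]oxy}triethylsilane
Product: 10 (2E,6R)-2,6-dimethyl-6-[(triethylsilyl)oxy]octa-2,7-dien-1-ol
Conditions: SeO2 (cat.), t-BuOOH, salicylic acid (cat.), CH2Cl2, rt
Reagents that add atoms: selenium dioxide O=[Se]=O; tert-butyl hydroperoxide CC(C)(C)OO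
Why: Selenium dioxide allylic oxidation (ene reaction, then [2,3]-shift) is known to oxidise the (E)-methyl group of a prenyl unit selectively; the vinyl group has no allylic hydrogen.

Step 8
Reactants: 10 (2E,6R)-2,6-dimethyl-6-[(triethylsilyl)oxy]octa-2,7-dien-1-ol
Product: 11 (2E,6R)-2,6-dimethyl-6-[(triethylsilyl)oxy]octa-2,7-dienal
Conditions: MnO2, CH2Cl2, rt
Reagents that add atoms: none
Why: Chemoselective MnO2 oxidation of a primary allylic alcohol to the (E)-enal; the silyl ether and alkene geometry are unaffected.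

Step 9
Reactants: 7 (2R,5S)-5-bromo-2-[(E)-2-iodoethenyl]-2,6,6-trimethyloxane; 11 (2E,6R)-2,6-dimethyl-6-[(triethylsilyl)oxy]octa-2,7-dienal
Product: 13 (1E,4E,8R)-1-[(2R,5S)-5-bromo-2,6,6-trimethyloxan-2-yl]-4,8-dimethyl-8-[(triethylsilyl)oxy]deca-1,4,9-trien-3-ol (both C3 epimers), via alkenylchromium species 12 (not isolated)
Conditions: CrCl2, NiCl2 (cat.), DMSO/THF, rt
Reagents that add atoms: none
Why: Nozaki–Hiyama–Kishi coupling: Ni-catalysed formation of the alkenylchromium(III) species with retention of alkene geometry and its 1,2-addition to the enal; the new carbinol centre forms as a mixture, which does not matter because it is ionised in step 11.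

Step 10
Reactants: 13 (1E,4E,8R)-1-[(2R,5S)-5-bromo-2,6,6-trimethyloxan-2-yl]-4,8-dimethyl-8-[(triethylsilyl)oxy]deca-1,4,9-trien-3-ol
Product: 14 (1E,4E,8R)-1-[(2R,5S)-5-bromo-2,6,6-trimethyloxan-2-yl]-4,8-dimethyl-8-[(triethylsilyl)oxy]deca-1,4,9-trien-3-yl acetate
Conditions: Ac2O, Et3N, DMAP (cat.), CH2Cl2, 0 °C
Reagents that add atoms: acetic anhydride CC(=O)OC(C)=O
Why: DMAP-catalysed acetylation of the bis-allylic alcohol installs the leaving group for ionisation.

Step 11
Reactants: 14 (1E,4E,8R)-1-[(2R,5S)-5-bromo-2,6,6-trimethyloxan-2-yl]-4,8-dimethyl-8-[(triethylsilyl)oxy]deca-1,4,9-trien-3-yl acetate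
Product: 16 {[(1R,2S,4S)-2-bromo-4-{(2E,4E)-5-[(2R,5S)-5-bromo-2,6,6-trimethyloxan-2-yl]penta-2,4-dien-2-yl}-1-methylcyclohexyl]oxy}triethylsilane, via pentadienyl cation 15 (not isolated)
Conditions: SnBr4 (1.05 equiv), 2,6-di-tert-butyl-4-methylpyridine (0.3 equiv), CH2Cl2, −78 °C; quench Et3N/MeOH, aq. NaHCO3 at −78 °C
Reagents that add atoms: tin(IV) bromide Br[Sn](Br)(Br)Br
Why: Proposed new method: SnBr4 should ionise the bis-allylic acetate to the W-shaped pentadienyl cation 15 (ionisation of a doubly allylic ester is far easier than that of the tertiary silyl ether or of the oxane, whose ring C–O bond is not yet dienylic); the CH2 terminus of the vinyl group attacks the ring-side cation terminus while bromide from the acetatobromostannate counter-ion adds to the internal vinyl carbon in one anti addition, so that no free secondary cation needs to form. The closest known reactions are the SnBr4-mediated Prins cyclisation of α-acetoxy ethers onto a terminal vinyl group, which gives 4-bromo-oxanes with equatorial bromide, and allyl-cation-initiated cation–olefin cyclisations terminated by a vinyl group; new here is the pentadienyl cation as initiator next to an allylic silyl ether. The cyclohexane closes 6-endo-trig with respect to the vinyl group (5-exo closure would give a primary cation, and attack at the other cation termini would give eight- or ten-membered rings). In the chair transition state the dienyl group is equatorial and bromide enters anti to the forming C–C bond, which sets the two new stereocentres cis-1,3 (both equatorial); their sense relative to the linalool-derived carbinol carbon follows from the chair with CH3 equatorial and the small OSiEt3 axial, in which neither CH3 nor the ring C–C bond is aligned with the developing empty orbital, so a pinacol-type shift is disfavoured. The E,E-diene results from attack on the extended cation, whose geometry is inherited from the (E)-alkenes of 14. The step needs chemoselective ionisation and survival of the product, whose oxane C–O bond has become dienylic; one equivalent of SnBr4 at −78 °C, a hindered pyridine as proton trap and a cold basic quench are meant to secure this.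

Step 12
Reactants: 16 {[(1R,2S,4S)-2-bromo-4-{(2E,4E)-5-[(2R,5S)-5-bromo-2,6,6-trimethyloxan-2-yl]penta-2,4-dien-2-yl}-1-methylcyclohexyl]oxy}triethylsilane
Product: 17 (1R,2S,4S)-2-bromo-4-{(2E,4E)-5-[(2R,5S)-5-bromo-2,6,6-trimethyloxan-2-yl]penta-2,4-dien-2-yl}-1-methylcyclohexan-1-ol (CNP0199463.2)
Conditions: Bu4NF, AcOH (1:1), THF, 0 °C → rt
Reagents that add atoms: none
Why: Fluoride cleavage of the tertiary triethylsilyl ether under buffered, near-neutral conditions should spare the acid-labile dienylic oxane ether and avoid alkoxide-induced ring contraction of the cis-bromohydrin.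

**Compound list**

1 | geraniol | OC/C=C(\C)CCC=C(C)C | starting material
2 | [(2R,3R)-3-methyl-3-(4-methylpent-3-en-1-yl)oxiran-2-yl]methanol | OC[C@H]1O[C@]1(C)CCC=C(C)C | intermediate
3 | (4S)-4-[(2R)-2-hydroxy-6-methylhept-5-en-2-yl]-1,3-dioxolan-2-one | O=C1OC[C@H](O1)[C@](C)(O)CCC=C(C)C | intermediate
4 | (4S)-4-[(2R,5S)-5-bromo-2,6,6-trimethyloxan-2-yl]-1,3-dioxolan-2-one | O=C1OC[C@H](O1)[C@@]2(C)CC[C@H](Br)C(C)(C)O2 | intermediate
5 | (1S)-1-[(2R,5S)-5-bromo-2,6,6-trimethyloxan-2-yl]ethane-1,2-diol | OC[C@H](O)[C@@]1(C)CC[C@H](Br)C(C)(C)O1 | intermediate (not isolated)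
6 | (2R,5S)-5-bromo-2,6,6-trimethyloxane-2-carbaldehyde | O=C[C@@]1(C)CC[C@H](Br)C(C)(C)O1 | intermediate
7 | (2R,5S)-5-bromo-2-[(E)-2-iodoethenyl]-2,6,6-trimethyloxane | I/C=C/[C@@]1(C)CC[C@H](Br)C(C)(C)O1 | intermediate
8 | (R)-linalool, (3R)-3,7-dimethylocta-1,6-dien-3-ol | C=C[C@](C)(O)CCC=C(C)C | starting material
9 | {[(3R)-3,7-dimethylocta-1,6-dien-3-yl]oxy}triethylsilane | C=C[C@](C)(O[Si](CC)(CC)CC)CCC=C(C)C | intermediate
10 | (2E,6R)-2,6-dimethyl-6-[(triethylsilyl)oxy]octa-2,7-dien-1-ol | C=C[C@](C)(O[Si](CC)(CC)CC)CC/C=C(\C)CO | intermediate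
11 | (2E,6R)-2,6-dimethyl-6-[(triethylsilyl)oxy]octa-2,7-dienal | C=C[C@](C)(O[Si](CC)(CC)CC)CC/C=C(\C)C=O | intermediate
12 | dichloro{(E)-2-[(2R,5S)-5-bromo-2,6,6-trimethyloxan-2-yl]ethenyl}chromium(III) | Cl[Cr](Cl)/C=C/[C@@]1(C)CC[C@H](Br)C(C)(C)O1 | intermediate (not isolated)
13 | (1E,4E,8R)-1-[(2R,5S)-5-bromo-2,6,6-trimethyloxan-2-yl]-4,8-dimethyl-8-[(triethylsilyl)oxy]deca-1,4,9-trien-3-ol (both C3 epimers) | C=C[C@](C)(O[Si](CC)(CC)CC)CC/C=C(\C)C(O)/C=C/[C@@]1(C)CC[C@H](Br)C(C)(C)O1 | intermediate
14 | (1E,4E,8R)-1-[(2R,5S)-5-bromo-2,6,6-trimethyloxan-2-yl]-4,8-dimethyl-8-[(triethylsilyl)oxy]deca-1,4,9-trien-3-yl acetate | C=C[C@](C)(O[Si](CC)(CC)CC)CC/C=C(\C)C(OC(C)=O)/C=C/[C@@]1(C)CC[C@H](Br)C(C)(C)O1 | intermediate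
15 | W-shaped pentadienyl cation from 14, as its acetatotetrabromostannate ion pair | C=C[C@](C)(O[Si](CC)(CC)CC)CC[CH+]/C(C)=C/C=C/[C@@]1(C)CC[C@H](Br)C(C)(C)O1.CC(=O)O[Sn-](Br)(Br)(Br)Br | intermediate (not isolated)
16 | {[(1R,2S,4S)-2-bromo-4-{(2E,4E)-5-[(2R,5S)-5-bromo-2,6,6-trimethyloxan-2-yl]penta-2,4-dien-2-yl}-1-methylcyclohexyl]oxy}triethylsilane | C/C(=C\C=C\[C@@]1(C)CC[C@H](Br)C(C)(C)O1)[C@H]1CC[C@@](C)(O[Si](CC)(CC)CC)[C@@H](Br)C1 | intermediate
17 | (1R,2S,4S)-2-bromo-4-{(2E,4E)-5-[(2R,5S)-5-bromo-2,6,6-trimethyloxan-2-yl]penta-2,4-dien-2-yl}-1-methylcyclohexan-1-ol | C/C(=C\C=C\[C@@]1(C)CC[C@H](Br)C(C)(C)O1)[C@H]1CC[C@@](C)(O)[C@@H](Br)C1 | target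

**Step count**

Total: 12 steps. Longest linear sequence: 9 steps (steps 1–5 and 9–12, from geraniol).

**Steps most likely to fail**

1. Step 11 (Proposed new method). Three processes may defeat it:
   - The cation may collapse to dienyl bromides or lose a proton to trienes, because the vinyl group next to the silyloxy carbon is a weak nucleophile.
   - The silyl ether oxygen may capture the cation, closing a tetrahydrofuran with loss of the silyl group.
   - Face selectivity relative to the carbinol centre may be low (chair with CH3 axial), or a 1,2-shift may occur at the bromide-accepting carbon.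

   Fallback (known chemistry; sets out from vinyl iodide 7 and comes back at 16): the carbocycle is taken from the chiral pool instead of being closed. Commercial (S)-limonene 1,2-oxide (cis/trans mixture) is hydrolysed with dilute H2SO4 in THF/water to the trans-diaxial (1R,2R,4S)-1-methyl-4-(prop-1-en-2-yl)cyclohexane-1,2-diol F1. SO2Cl2/Et3N should convert it into the cyclic sulfate F2. LiBr in THF opens this by SN2 at the secondary carbon, with inversion, to the lithium bromocyclohexyl sulfate F3, and catalytic H2SO4/water hydrolyses it to the cis-bromohydrin F4 (Br equatorial, OH axial). Silylation (Et3SiOTf, 2,6-lutidine) gives the triethylsilyl ether F5, and ozonolysis of the isopropenyl group (O3, CH2Cl2, −78 °C; Me2S) gives the methyl ketone F6. Boron–Wittig olefination with lithiated bis(pinacolato)borylmethane should give the (E)-alkenyl boronate F7. Suzuki coupling of F7 with 7 (Pd(PPh3)4, aq. K3PO4, THF) should then give 16 with retention of both alkene geometries.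

2. Step 3. The bromonium ion may be opened 5-exo at the secondary carbon, giving the bromoisopropyl-tetrahydrofuran, and irreversible bromonium formation may erode the facial selectivity at the CHBr carbon.

   Fallback (sets out from 3 and comes back at 4): mercury(II) trifluoroacetate in nitromethane closes the oxane at the tertiary carbon; oxymercuration is more strictly Markovnikov than bromonium opening and is reversible, so it should settle on the all-equatorial chair. Aqueous KBr then gives the alkylmercuric bromide F8, and brominolysis with Br2/LiBr in pyridine in the dark, which proceeds with retention at carbon, should give 4.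

3. Step 9. The alkenylchromium species may form slowly from iodide 7, whose alkene carbon is bound to a quaternary centre, so that protodeiodination and reductive dimerisation take over.

   Fallback (sets out from 11 and 6, comes back at 16): the roles are reversed. Takai olefination of enal 11 (CrCl2, CHI3) gives the (1E,3E)-dienyl iodide F9, and its Nozaki–Hiyama–Kishi addition to aldehyde 6 gives the dienylic alcohol F10. Acetylation gives the acetate F11. Under the conditions of step 11, F11 should ionise to the same cation 15, and the route is rejoined at 16.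

**Further compounds**

F1 | step 11 | (1R,2R,4S)-1-methyl-4-(prop-1-en-2-yl)cyclohexane-1,2-diol | CC(=C)[C@H]1CC[C@@](C)(O)[C@H](O)C1
F2 | step 11 | cyclic sulfate of F1 (trans-fused 1,3,2-dioxathiolane 2,2-dioxide) | CC(=C)[C@H]1CC[C@@]2(C)OS(=O)(=O)O[C@@H]2C1
F3 | step 11 | lithium (1R,2S,4S)-2-bromo-1-methyl-4-(prop-1-en-2-yl)cyclohexyl sulfate | CC(=C)[C@H]1CC[C@@](C)(OS(=O)(=O)[O-])[C@@H](Br)C1.[Li+]
F4 | step 11 | (1R,2S,4S)-2-bromo-1-methyl-4-(prop-1-en-2-yl)cyclohexan-1-ol | CC(=C)[C@H]1CC[C@@](C)(O)[C@@H](Br)C1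
F5 | step 11 | {[(1R,2S,4S)-2-bromo-1-methyl-4-(prop-1-en-2-yl)cyclohexyl]oxy}triethylsilane | CC(=C)[C@H]1CC[C@@](C)(O[Si](CC)(CC)CC)[C@@H](Br)C1
F6 | step 11 | 1-{(1S,3S,4R)-3-bromo-4-methyl-4-[(triethylsilyl)oxy]cyclohexyl}ethan-1-one | CC(=O)[C@H]1CC[C@@](C)(O[Si](CC)(CC)CC)[C@@H](Br)C1
F7 | step 11 | {[(1R,2S,4S)-2-bromo-1-methyl-4-[(E)-1-(4,4,5,5-tetramethyl-1,3,2-dioxaborolan-2-yl)prop-1-en-2-yl]cyclohexyl]oxy}triethylsilane | C/C(=C\B1OC(C)(C)C(C)(C)O1)[C@H]1CC[C@@](C)(O[Si](CC)(CC)CC)[C@@H](Br)C1
F8 | step 3 | bromo{(3S,6R)-2,2,6-trimethyl-6-[(4S)-2-oxo-1,3-dioxolan-4-yl]oxan-3-yl}mercury | O=C1OC[C@H](O1)[C@@]2(C)CC[C@H]([Hg]Br)C(C)(C)O2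
F9 | step 9 | {[(3R,6E,8E)-9-iodo-3,7-dimethylnona-1,6,8-trien-3-yl]oxy}triethylsilane | C=C[C@](C)(O[Si](CC)(CC)CC)CC/C=C(\C)/C=C/I
F10 | step 9 | (2E,4E,8R)-1-[(2R,5S)-5-bromo-2,6,6-trimethyloxan-2-yl]-4,8-dimethyl-8-[(triethylsilyl)oxy]deca-2,4,9-trien-1-ol (both C1 epimers) | C=C[C@](C)(O[Si](CC)(CC)CC)CC/C=C(\C)/C=C/C(O)[C@@]1(C)CC[C@H](Br)C(C)(C)O1
F11 | step 9 | (2E,4E,8R)-1-[(2R,5S)-5-bromo-2,6,6-trimethyloxan-2-yl]-4,8-dimethyl-8-[(triethylsilyl)oxy]deca-2,4,9-trien-1-yl acetate | C=C[C@](C)(O[Si](CC)(CC)CC)CC/C=C(\C)/C=C/C(OC(C)=O)[C@@]1(C)CC[C@H](Br)C(C)(C)O1
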